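**Strategy.** In elemane numbering, the cyclohexane (C5–C10) bears a quaternary C10 (methyl, vinyl C1=C2) next to C5 with its C3=C4 methylidene unit. This trans-1,2-dialkenylcyclohexane is the Cope retron of an (E,E)-cyclodeca-1,5-diene, and O8–C8–C7–C11=C13 is a homoallylic alcohol. Copying the presumed biosynthesis (germacrane to elemane), the key step closes a ten-membered germacradiene by chromium-mediated allylation of the C8 aldehyde by the C13 bromide (C7–C8 bond). Without isolation, the germacradiene then undergoes transannular Cope rearrangement (C5–C10 bond, C2–C3 opened). The precursor is an acyclic trienyl aldehyde–allylic bromide whose single stereocentre, silylated C6, comes from catalytic asymmetric alkynylation.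

Key step: step 12

Remark (numbering): elemane/germacrane numbers are used throughout. Ring carbons are C5–C10: C10 is quaternary with methyl C14 and vinyl C1=C2, C9 is the CH2, C8 bears the acyloxy group, C7 the acrylate, C6 the free OH. C5 carries C4(=C3H2)–C15H2O, and C7 carries C11(=C13H2)–C12O2Me.

Remark (assumptions): 1 and 27 are taken as catalogue chemicals. The ProPhenol antipode named in step 6 is the one expected to give the 6R carbinol from an enal; if the sense proved opposite, the other antipode would be used.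

**Step 1**
Reactants: 1 tert-butyl(but-3-yn-1-yloxy)dimethylsilane; 2 oxirane
Product: 4 (E)-6-(tert-butyldimethylsilyloxy)-4-methylhex-3-en-1-ol, via alkenylalane 3 (not isolated)
Conditions: AlMe3, Cp2ZrCl2 (cat.), CH2Cl2, 0 → 23 °C; then n-BuLi, THF, −78 °C; then 2, −78 → 0 °C
Reagents that add atoms: trimethylaluminium C[Al](C)C
Why: Negishi zirconium-catalysed carboalumination adds methyl and aluminium syn across the terminal alkyne with methyl on the internal carbon, and the alkenylalanate formed with n-BuLi opens oxirane with retention, so the C1=C10 alkene is set E.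

**Step 2**
Reactants: 4
Product: 5 (E)-(6-bromo-3-methylhex-3-en-1-yloxy)(tert-butyl)dimethylsilane
Conditions: CBr4, PPh3, CH2Cl2, 0 °C
Reagents that add atoms: carbon tetrabromide BrC(Br)(Br)Br
Why: Appel bromination of the primary alcohol under neutral conditions that leave the silyl ether and the alkene untouched.

**Step 3**
Reactants: 5; 6 prop-2-yn-1-ol
Product: 10 (Z)-3-iodo-2-[(E)-6-(tert-butyldimethylsilyloxy)-4-methylhex-3-en-1-yl]prop-2-en-1-ol, via Grignard reagent 7 (not isolated), via magnesium alkoxide 8 (not isolated), via magnesacycle 9 (not isolated)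
Conditions: 5, Mg, THF, 40 °C; separately 6, i-PrMgCl, THF, 0 °C; then 7, CuI (cat.), 0 → 23 °C; then I2, −40 → 0 °C
Reagents that add atoms: iodine II
Why: Copper-catalysed anti-carbomagnesiation of the propargyl alkoxide puts the alkyl group on the internal alkyne carbon (C4) and magnesium on C5, held cis to the CH2O group in chelate 9, and iodinolysis with retention gives iodine cis to C15, which fixes the C4=C5 geometry (C3 trans to the future C6).

**Step 4**
Reactants: 10
Product: 11 tert-butyl{(Z)-3-iodo-2-[(E)-6-(tert-butyldimethylsilyloxy)-4-methylhex-3-en-1-yl]prop-2-en-1-yloxy}diphenylsilane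
Conditions: TBDPSCl, imidazole, CH2Cl2, 23 °C
Reagents that add atoms: tert-butyl(chloro)diphenylsilane CC(C)(C)[Si](Cl)(c1ccccc1)c1ccccc1
Why: Silyl ether formation; the bulky TBDPS group is chosen because it resists O-to-C silyl migration in the alkenyllithium of step 5 and survives the selective desilylation of step 10.

**Step 5**
Reactants: 11
Product: 13 (2Z,6E)-9-(tert-butyldimethylsilyloxy)-3-[(tert-butyldiphenylsilyloxy)methyl]-7-methylnona-2,6-dienal, via alkenyllithium 12 (not isolated)
Conditions: t-BuLi (2 equiv), Et2O, −78 °C; then DMF, −78 → 0 °C; aq. NH4Cl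
Reagents that add atoms: N,N-dimethylformamide CN(C)C=O
Why: Iodine–lithium exchange with retention of alkene geometry followed by formylation with DMF (Bouveault aldehyde synthesis) should give the (Z)-enal.

**Step 6**
Reactants: 13; 14 methyl prop-2-ynoate
Product: 16 methyl (4R,5Z,9E)-12-(tert-butyldimethylsilyloxy)-6-[(tert-butyldiphenylsilyloxy)methyl]-4-hydroxy-10-methyldodeca-5,9-dien-2-ynoate, via zinc acetylide 15 (not isolated)
Conditions: (S,S)-ProPhenol (cat.), Me2Zn, 14, PhMe, 23 °C; then 13, 4 °C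
Reagents that add atoms: none
Why: Zinc–ProPhenol-catalysed asymmetric alkynylation, in which the dinuclear zinc catalyst binds the enal and delivers acetylide 15 to one face of the C6 carbonyl, sets C6 (R), the only stereocentre carried into the key step.

**Step 7**
Reactants: 16
Product: 17 methyl (4R,5Z,9E)-4,12-bis(tert-butyldimethylsilyloxy)-6-[(tert-butyldiphenylsilyloxy)methyl]-10-methyldodeca-5,9-dien-2-ynoate
Conditions: TBSCl, imidazole, DMF, 23 °C
Reagents that add atoms: tert-butyl(chloro)dimethylsilane CC(C)(C)[Si](C)(C)Cl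
Why: Silylation of the secondary propargylic alcohol protects O6 through the ring closure and blocks its lactonization onto C12.

**Step 8**
Reactants: 17
Product: 19 methyl (2Z,4R,5Z,9E)-4,12-bis(tert-butyldimethylsilyloxy)-6-[(tert-butyldiphenylsilyloxy)methyl]-2-(hydroxymethyl)-10-methyldodeca-2,5,9-trienoate, via alumino-enoate 18 (not isolated)
Conditions: i-Bu2AlH, HMPA, THF, 0 °C; then CH2O (gas), −78 → 0 °C; Rochelle salt
Reagents that add atoms: formaldehyde C=O
Why: Conjugate hydroalumination of the ynoate (syn, hydride to C7 and aluminium to C11) followed by aldol addition of alumino-enoate 18 to formaldehyde with retention installs C13 trans to C6 (reductive aldol of the vinylalumination type).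

**Step 9**
Reactants: 19
Product: 20 methyl (2E,4R,5Z,9E)-2-(bromomethyl)-4,12-bis(tert-butyldimethylsilyloxy)-6-[(tert-butyldiphenylsilyloxy)methyl]-10-methyldodeca-2,5,9-trienoate
Conditions: CBr4, PPh3, CH2Cl2, −20 → 0 °C
Reagents that add atoms: carbon tetrabromide BrC(Br)(Br)Br
Why: Appel bromination of the primary allylic alcohol with retention of alkene geometry gives the 2-(bromomethyl)enoate needed for allylmetal formation.

**Step 10**
Reactants: 20
Product: 21 methyl (2E,4R,5Z,9E)-2-(bromomethyl)-4-(tert-butyldimethylsilyloxy)-6-[(tert-butyldiphenylsilyloxy)methyl]-12-hydroxy-10-methyldodeca-2,5,9-trienoate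
Conditions: camphorsulfonic acid (cat.), MeOH/CH2Cl2, 0 °C
Reagents that add atoms: none
Why: Acid-catalysed methanolysis should remove the unhindered primary TBS ether much faster than the secondary TBS ether at C6 and the primary TBDPS ether at C15 (selective desilylation).

**Step 11**
Reactants: 21
Product: 22 methyl (2E,4R,5Z,9E)-2-(bromomethyl)-4-(tert-butyldimethylsilyloxy)-6-[(tert-butyldiphenylsilyloxy)methyl]-10-methyl-12-oxododeca-2,5,9-trienoate
Conditions: Dess–Martin periodinane, NaHCO3, CH2Cl2, 0 °C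
Reagents that add atoms: none
Why: Dess–Martin oxidation under buffered, amine-free conditions should give the β,γ-unsaturated aldehyde without moving the C1=C10 alkene into conjugation and without touching the allylic bromide.

**Step 12**
Reactants: 22
Product: 26 methyl 6α-(tert-butyldimethylsilyloxy)-15-(tert-butyldiphenylsilyloxy)-8α-hydroxyelema-1,3,11(13)-trien-12-oate, via allylchromium 23 (not isolated), via germacradiene silyl ether 24 (not isolated), via elemane silyl ether 25 (not isolated)
Conditions: CrCl2 (excess), Me3SiCl, THF (2 mM, slow addition of 22), 23 °C; then Et3N, PhMe, 100 °C; then citric acid, MeOH, 23 °C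
Reagents that add atoms: none
Why: Nozaki–Hiyama–Kishi-type carbonyl allylation followed by Cope rearrangement: two equivalents of CrCl2 turn the allylic bromide into allylchromium 23, whose C7 terminus adds to the C8 aldehyde through a six-membered chair transition state (SE2', leaving the C11=C13 methylene), and Me3SiCl silylates the chromium alkoxide so that O8 cannot attack the C12 ester. The closest known chemistry is the chromium-mediated closure of germacrane rings by intramolecular allylation and the thermal germacradiene-to-elemadiene Cope rearrangement of germacrene-type terpenes. The ten-membered ring closes in the 10-exo-trig mode, and the cyclohexane then closes transannularly as the C5–C10 bond of a chair-like [3,3] shift that opens C2–C3. C7 is controlled by the C6 silyloxy centre (C6–H eclipsed with C7=C11 to avoid allylic 1,3-strain, bond formation anti to the silyl ether on the face that carries the C5 tether) and C8 by the chair allylation transition state with C6 and C9 equatorial, which gives the anti relationship, so that O6, C11 and O8 sit pseudo-equatorial as in 6α,8α-dioxygenated germacranes. C5 and C10 follow from the trans geometry of both ring alkenes and the chair–chair Cope transition state that keeps the C6, C7 and C8 substituents equatorial (C14 and H5 trans-diaxial). The step needs cyclization to beat oligomerization (high dilution), the anti,anti diastereomer, and a Cope equilibrium on the elemane side, which release of medium-ring strain and the absence of a lactone holding the ten-membered ring should secure, while Et3N keeps the hot mixture free of acid that would trigger transannular cyclization.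

**Step 13**
Reactants: 27 2-(hydroxymethyl)prop-2-enoic acid
Product: 29 2-[(tert-butyldimethylsilyloxy)methyl]prop-2-enoic acid, via silyl ester 28 (not isolated)
Conditions: TBSCl (2.2 equiv), imidazole, DMF, 23 °C; then K2CO3, MeOH/THF/H2O, 0 °C; 1 M HCl to pH 4
Reagents that add atoms: tert-butyl(chloro)dimethylsilane CC(C)(C)[Si](C)(C)Cl
Why: Silylation of both the hydroxyl and the carboxyl group followed by selective hydrolysis of the labile silyl ester gives the O-protected acid.

**Step 14**
Reactants: 26; 29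
Product: 31 methyl 6α-(tert-butyldimethylsilyloxy)-15-(tert-butyldiphenylsilyloxy)-8α-{2-[(tert-butyldimethylsilyloxy)methyl]acryloyloxy}elema-1,3,11(13)-trien-12-oate, via mixed anhydride 30 (not isolated)
Conditions: 29, 2,4,6-trichlorobenzoyl chloride, Et3N, PhMe, 23 °C; then 26, DMAP, PhMe, 23 °C
Reagents that add atoms: none
Why: Yamaguchi esterification, in which mixed anhydride 30 acylates the hindered equatorial 8-OH under DMAP catalysis while O6 and O15 are silylated and cannot compete.

**Step 15**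
Reactants: 31
Product: 32 elemacarmanin
Conditions: HF·pyridine, pyridine, THF, 0 → 23 °C
Reagents that add atoms: none
Why: Fluoride-induced cleavage of all three silyl ethers (global desilylation) in a buffered, mildly acidic medium that should avoid acyl migration from O8 to O6, conjugate addition, and lactonization of the freed 6-OH onto the C12 ester.

**Compound list**

1 | tert-butyl(but-3-yn-1-yloxy)dimethylsilane | C#CCCO[Si](C)(C)C(C)(C)C | starting material
2 | oxirane | C1CO1 | starting material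
3 | (E)-[4-(tert-butyldimethylsilyloxy)-2-methylbut-1-en-1-yl]dimethylalane | C[Al](C)/C=C(\C)CCO[Si](C)(C)C(C)(C)C | intermediate (not isolated)
4 | (E)-6-(tert-butyldimethylsilyloxy)-4-methylhex-3-en-1-ol | OCC/C=C(\C)CCO[Si](C)(C)C(C)(C)C | intermediate
5 | (E)-(6-bromo-3-methylhex-3-en-1-yloxy)(tert-butyl)dimethylsilane | BrCC/C=C(\C)CCO[Si](C)(C)C(C)(C)C | intermediate
6 | prop-2-yn-1-ol | C#CCO | starting material
7 | (E)-[6-(tert-butyldimethylsilyloxy)-4-methylhex-3-en-1-yl]magnesium bromide | Br[Mg]CC/C=C(\C)CCO[Si](C)(C)C(C)(C)C | intermediate (not isolated)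
8 | chloromagnesium prop-2-yn-1-olate | C#CCO[Mg]Cl | intermediate (not isolated)
9 | 4-[(E)-6-(tert-butyldimethylsilyloxy)-4-methylhex-3-en-1-yl]-2,5-dihydro-1,2-oxamagnesole (cyclic alkenylmagnesium alkoxide) | C1(CC/C=C(\C)CCO[Si](C)(C)C(C)(C)C)=C[Mg]OC1 | intermediate (not isolated)
10 | (Z)-3-iodo-2-[(E)-6-(tert-butyldimethylsilyloxy)-4-methylhex-3-en-1-yl]prop-2-en-1-ol | I/C=C(/CC/C=C(\C)CCO[Si](C)(C)C(C)(C)C)CO | intermediate
11 | TBDPS ether of 10 | I/C=C(/CC/C=C(\C)CCO[Si](C)(C)C(C)(C)C)CO[Si](c1ccccc1)(c1ccccc1)C(C)(C)C | intermediate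
12 | (Z)-alkenyllithium from 11 (Li in place of I) | [Li]/C=C(/CC/C=C(\C)CCO[Si](C)(C)C(C)(C)C)CO[Si](c1ccccc1)(c1ccccc1)C(C)(C)C | intermediate (not isolated)
13 | (2Z,6E)-9-(tert-butyldimethylsilyloxy)-3-[(tert-butyldiphenylsilyloxy)methyl]-7-methylnona-2,6-dienal | O=C/C=C(/CC/C=C(\C)CCO[Si](C)(C)C(C)(C)C)CO[Si](c1ccccc1)(c1ccccc1)C(C)(C)C | intermediate
14 | methyl prop-2-ynoate | C#CC(=O)OC | starting material
15 | methyl 3-(methylzincio)prop-2-ynoate | C[Zn]C#CC(=O)OC | intermediate (not isolated)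
16 | methyl (4R,5Z,9E)-12-(tert-butyldimethylsilyloxy)-6-[(tert-butyldiphenylsilyloxy)methyl]-4-hydroxy-10-methyldodeca-5,9-dien-2-ynoate | COC(=O)C#C[C@H](O)/C=C(/CC/C=C(\C)CCO[Si](C)(C)C(C)(C)C)CO[Si](c1ccccc1)(c1ccccc1)C(C)(C)C | intermediate
17 | 4-O-TBS ether of 16 | COC(=O)C#C[C@H](O[Si](C)(C)C(C)(C)C)/C=C(/CC/C=C(\C)CCO[Si](C)(C)C(C)(C)C)CO[Si](c1ccccc1)(c1ccccc1)C(C)(C)C | intermediate
18 | methyl 2-(diisobutylalumino)-2-enoate from 17 (Al on C11, trans to C6) | CC(C)C[Al](CC(C)C)/C(C(=O)OC)=C/[C@H](O[Si](C)(C)C(C)(C)C)/C=C(/CC/C=C(\C)CCO[Si](C)(C)C(C)(C)C)CO[Si](c1ccccc1)(c1ccccc1)C(C)(C)C | intermediate (not isolated)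
19 | methyl (2Z,4R,5Z,9E)-4,12-bis(tert-butyldimethylsilyloxy)-6-[(tert-butyldiphenylsilyloxy)methyl]-2-(hydroxymethyl)-10-methyldodeca-2,5,9-trienoate | COC(=O)/C(CO)=C\[C@H](O[Si](C)(C)C(C)(C)C)/C=C(/CC/C=C(\C)CCO[Si](C)(C)C(C)(C)C)CO[Si](c1ccccc1)(c1ccccc1)C(C)(C)C | intermediate
20 | methyl (2E,4R,5Z,9E)-2-(bromomethyl)-4,12-bis(tert-butyldimethylsilyloxy)-6-[(tert-butyldiphenylsilyloxy)methyl]-10-methyldodeca-2,5,9-trienoate | COC(=O)/C(CBr)=C\[C@H](O[Si](C)(C)C(C)(C)C)/C=C(/CC/C=C(\C)CCO[Si](C)(C)C(C)(C)C)CO[Si](c1ccccc1)(c1ccccc1)C(C)(C)C | intermediate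
21 | 12-hydroxy compound from 20 (C8 alcohol) | COC(=O)/C(CBr)=C\[C@H](O[Si](C)(C)C(C)(C)C)/C=C(/CC/C=C(\C)CCO)CO[Si](c1ccccc1)(c1ccccc1)C(C)(C)C | intermediate
22 | 12-oxo compound (C8 aldehyde, cyclization precursor) | COC(=O)/C(CBr)=C\[C@H](O[Si](C)(C)C(C)(C)C)/C=C(/CC/C=C(\C)CC=O)CO[Si](c1ccccc1)(c1ccccc1)C(C)(C)C | intermediate
23 | allylchromium dichloride from 22 (Cr on C13) | COC(=O)/C(C[Cr](Cl)Cl)=C\[C@H](O[Si](C)(C)C(C)(C)C)/C=C(/CC/C=C(\C)CC=O)CO[Si](c1ccccc1)(c1ccccc1)C(C)(C)C | intermediate (not isolated)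
24 | methyl 6α-(tert-butyldimethylsilyloxy)-15-(tert-butyldiphenylsilyloxy)-8α-(trimethylsilyloxy)germacra-1(10),4,11(13)-trien-12-oate, both ring alkenes trans | C[Si](C)(C)O[C@H]1C/C(C)=C/CC/C(CO[Si](c2ccccc2)(c2ccccc2)C(C)(C)C)=C/[C@@H](O[Si](C)(C)C(C)(C)C)[C@@H]1C(=C)C(=O)OC | intermediate (not isolated)
25 | methyl 6α-(tert-butyldimethylsilyloxy)-15-(tert-butyldiphenylsilyloxy)-8α-(trimethylsilyloxy)elema-1,3,11(13)-trien-12-oate | C=C[C@]1(C)C[C@H](O[Si](C)(C)C)[C@@H](C(=C)C(=O)OC)[C@H](O[Si](C)(C)C(C)(C)C)[C@H]1C(=C)CO[Si](c1ccccc1)(c1ccccc1)C(C)(C)C | intermediate (not isolated)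
26 | methyl 6α-(tert-butyldimethylsilyloxy)-15-(tert-butyldiphenylsilyloxy)-8α-hydroxyelema-1,3,11(13)-trien-12-oate | C=C[C@]1(C)C[C@H](O)[C@@H](C(=C)C(=O)OC)[C@H](O[Si](C)(C)C(C)(C)C)[C@H]1C(=C)CO[Si](c1ccccc1)(c1ccccc1)C(C)(C)C | intermediate
27 | 2-(hydroxymethyl)prop-2-enoic acid | C=C(CO)C(=O)O | starting material
28 | tert-butyldimethylsilyl 2-[(tert-butyldimethylsilyloxy)methyl]prop-2-enoate | C=C(CO[Si](C)(C)C(C)(C)C)C(=O)O[Si](C)(C)C(C)(C)C | intermediate (not isolated)
29 | 2-[(tert-butyldimethylsilyloxy)methyl]prop-2-enoic acid | C=C(CO[Si](C)(C)C(C)(C)C)C(=O)O | intermediate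
30 | 2-[(tert-butyldimethylsilyloxy)methyl]prop-2-enoic 2,4,6-trichlorobenzoic anhydride | C=C(CO[Si](C)(C)C(C)(C)C)C(=O)OC(=O)c1c(Cl)cc(Cl)cc1Cl | intermediate (not isolated)
31 | tris-silylated elemacarmanin (6-O-TBS, 15-O-TBDPS, side-chain O-TBS) | C=C[C@]1(C)C[C@H](OC(=O)C(=C)CO[Si](C)(C)C(C)(C)C)[C@@H](C(=C)C(=O)OC)[C@H](O[Si](C)(C)C(C)(C)C)[C@H]1C(=C)CO[Si](c1ccccc1)(c1ccccc1)C(C)(C)C | intermediate
32 | elemacarmanin | C=C[C@]1(C)C[C@H](OC(=O)C(=C)CO)[C@@H](C(=C)C(=O)OC)[C@H](O)[C@H]1C(=C)CO | target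

**Step count.** Total: 15 steps. Longest linear sequence: 14 steps (steps 1–12, 14, 15); step 13 is a one-step side branch.

**Steps most likely to fail, with fallbacks**

Step 12. The ring closure may show poor facial selectivity at C7/C8, the O8 alkoxide may lactonize onto C12 before it is silylated, or oligomerization may win. The fallback is a lactone-templated closure that sets out from 20. Aqueous HF in MeCN at 0 °C should remove both TBS groups, and the freed 6-OH, cis to the ester, should close the butenolide to give (R)-3-(bromomethyl)-5-[(1Z,5E)-2-[(tert-butyldiphenylsilyloxy)methyl]-8-hydroxy-6-methylocta-1,5-dien-1-yl]furan-2(5H)-one F1. Dess–Martin oxidation gives the corresponding aldehyde F2. CrCl2 in THF at high dilution closes the ten-membered ring onto the rigid bromomethylbutenolide (the established germacranolide closure, expected to give the trans-fused lactone) to 15-(tert-butyldiphenylsilyloxy)-8α-hydroxygermacra-1(10),4,11(13)-trien-12,6α-olide F3. Heating F3 in toluene should give the Cope product 15-(tert-butyldiphenylsilyloxy)-8α-hydroxyelema-1,3,11(13)-trien-12,6α-olide F4. Yamaguchi acylation with 29 gives the 8-O-acyl elemanolide F5, and HF·pyridine gives the desilylated 8α-[2-(hydroxymethyl)acryloyloxy]-15-hydroxyelema-1,3,11(13)-trien-12,6α-olide F6. Mild methanolysis of the strained trans-fused lactone (K2CO3 cat., MeOH, 0 °C) comes back to the route at 32; this last methanolysis must compete with conjugate addition of methoxide to the three acrylate units and with cleavage of the 8-O ester.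

Step 8. The ester may be over-reduced, the aluminium enolate may be captured poorly by formaldehyde, or alkene geometry may be lost. The fallback sets out from 17. Palladium-catalysed syn hydrostannation (Bu3SnH, Pd(PPh3)4, THF, 0 °C) places tin on C11 to give the methyl 2-(tributylstannyl)-2-enoate F7. Iododestannylation (I2, CH2Cl2, 0 °C) gives the methyl 2-iodo-2-enoate F8 with retention. Stille coupling with (tributylstannyl)methanol (Pd(PPh3)4, dioxane, 80 °C) comes back to the route at 19.

Step 6. Enantioselectivity may be low on the hindered (Z)-enal, or the enal may isomerize from Z to E under the Lewis-acidic conditions. The fallback sets out from 13. Lithium 3-methoxy-3-oxoprop-1-yn-1-ide F9 (from 14 and LDA, THF, −78 °C) adds to 13 to give the racemic 4-hydroxy ynoate F10. MnO2 oxidation gives the 4-oxo ynoate F11. Corey–Bakshi–Shibata reduction ((R)-Me-CBS, catecholborane, −78 °C, alkynyl group expected to act as the small substituent) comes back to the route at 16.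

**Further compounds**

F1 | step 12 | (R)-3-(bromomethyl)-5-[(1Z,5E)-2-[(tert-butyldiphenylsilyloxy)methyl]-8-hydroxy-6-methylocta-1,5-dien-1-yl]furan-2(5H)-one | BrCC1=C[C@@H](/C=C(/CC/C=C(\C)CCO)CO[Si](c2ccccc2)(c2ccccc2)C(C)(C)C)OC1=O
F2 | step 12 | (R)-3-(bromomethyl)-5-[(1Z,5E)-2-[(tert-butyldiphenylsilyloxy)methyl]-6-methyl-8-oxoocta-1,5-dien-1-yl]furan-2(5H)-one | BrCC1=C[C@@H](/C=C(/CC/C=C(\C)CC=O)CO[Si](c2ccccc2)(c2ccccc2)C(C)(C)C)OC1=O
F3 | step 12 | 15-(tert-butyldiphenylsilyloxy)-8α-hydroxygermacra-1(10),4,11(13)-trien-12,6α-olide, both ring alkenes trans | O[C@H]1C/C(C)=C/CC/C(CO[Si](c2ccccc2)(c2ccccc2)C(C)(C)C)=C/[C@H]2OC(=O)C(=C)[C@H]12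
F4 | step 12 | 15-(tert-butyldiphenylsilyloxy)-8α-hydroxyelema-1,3,11(13)-trien-12,6α-olide | C=C[C@]1(C)C[C@H](O)[C@H]2C(=C)C(=O)O[C@@H]2[C@H]1C(=C)CO[Si](c1ccccc1)(c1ccccc1)C(C)(C)C
F5 | step 12 | 8α-{2-[(tert-butyldimethylsilyloxy)methyl]acryloyloxy}-15-(tert-butyldiphenylsilyloxy)elema-1,3,11(13)-trien-12,6α-olide | C=C[C@]1(C)C[C@H](OC(=O)C(=C)CO[Si](C)(C)C(C)(C)C)[C@H]2C(=C)C(=O)O[C@@H]2[C@H]1C(=C)CO[Si](c1ccccc1)(c1ccccc1)C(C)(C)C
F6 | step 12 | 8α-[2-(hydroxymethyl)acryloyloxy]-15-hydroxyelema-1,3,11(13)-trien-12,6α-olide | C=C[C@]1(C)C[C@H](OC(=O)C(=C)CO)[C@H]2C(=C)C(=O)O[C@@H]2[C@H]1C(=C)CO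
F7 | step 8 | methyl (4R)-4,12-bis(tert-butyldimethylsilyloxy)-6-[(tert-butyldiphenylsilyloxy)methyl]-10-methyl-2-(tributylstannyl)dodeca-2,5,9-trienoate (Sn trans to C6) | CCCC[Sn](CCCC)(CCCC)/C(C(=O)OC)=C/[C@H](O[Si](C)(C)C(C)(C)C)/C=C(/CC/C=C(\C)CCO[Si](C)(C)C(C)(C)C)CO[Si](c1ccccc1)(c1ccccc1)C(C)(C)C
F8 | step 8 | methyl (4R)-4,12-bis(tert-butyldimethylsilyloxy)-6-[(tert-butyldiphenylsilyloxy)methyl]-2-iodo-10-methyldodeca-2,5,9-trienoate (I trans to C6) | I/C(C(=O)OC)=C/[C@H](O[Si](C)(C)C(C)(C)C)/C=C(/CC/C=C(\C)CCO[Si](C)(C)C(C)(C)C)CO[Si](c1ccccc1)(c1ccccc1)C(C)(C)C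
F9 | step 6 | lithium 3-methoxy-3-oxoprop-1-yn-1-ide | [Li]C#CC(=O)OC
F10 | step 6 | racemic methyl (5Z,9E)-12-(tert-butyldimethylsilyloxy)-6-[(tert-butyldiphenylsilyloxy)methyl]-4-hydroxy-10-methyldodeca-5,9-dien-2-ynoate | COC(=O)C#CC(O)/C=C(/CC/C=C(\C)CCO[Si](C)(C)C(C)(C)C)CO[Si](c1ccccc1)(c1ccccc1)C(C)(C)C
F11 | step 6 | methyl (5Z,9E)-12-(tert-butyldimethylsilyloxy)-6-[(tert-butyldiphenylsilyloxy)methyl]-10-methyl-4-oxododeca-5,9-dien-2-ynoate | COC(=O)C#CC(=O)/C=C(/CC/C=C(\C)CCO[Si](C)(C)C(C)(C)C)CO[Si](c1ccccc1)(c1ccccc1)C(C)(C)C
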